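Take the vessel: reagent and free catalyst stand in it, starting material runs in at a steady rate, and target is read against the whole charge.

common to all: starting material 0.50 M (fed, over 80 min)
- violet: reagent 2 M; free catalyst 0.56 mM; run made earlier
- amber: reagent 2 M; free catalyst 1.2 mM; run made earlier
- green: reagent 2 M; free catalyst 2.7 mM; run made earlier
- north: reagent 2.00 M; free catalyst 3.0 mM; time 80 min
- south-east: reagent 2.00 M; free catalyst 1.0 mM; time 80 min
- east: reagent 2.00 M; free catalyst 0.50 mM; time 80 min
- south: reagent 2.00 M; free catalyst 1.5 mM; time 80 min

| run | time / min | target / % |
|---|---|---|
| violet | 12.0 | 1.5 |
| violet | 25.0 | 7.9 |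
| violet | 30.0 | 9.6 |
| violet | 50.0 | 18.4 |
| violet | 60.0 | 21.8 |
| amber | 5.00 | 0.7 |
| amber | 8.00 | 2.1 |
| amber | 15.0 | 6.2 |
| amber | 30.0 | 16.8 |
| amber | 60.0 | 36.3 |
| green | 5.00 | 1.4 |
| green | 15.0 | 9.3 |
| green | 25.0 | 19.6 |
| green | 40.0 | 32.3 |
| green | 60.0 | 45.3 |

(standard deviation of a reading: 0.5 percentage points)

* ranking by amount of target, in percent of the starting material charged, from high to low, at 80 min (north / south-east / east / south)
* the same order at 15 min (north / south-east / east / south)
* the amount of target, in percent of the starting material charged of the flask you put first, at 80 min
* the amount of target, in percent of the starting material charged of the flask you put last, at 80 min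

Find the concentration that sets the order of the rate. From 5.00 min to 15.0 min amber's target rises by a factor of 8.86, and the square of time by 9.00; with a scatter of 0.5 percentage points on a first reading of 0.7% that ratio is rough, but it points to a rate that follows the starting material that has built up. Reagent at 2.00 M stands above the charge of 0.50 M, so hold c(reagent) constant and treat the step as pseudo-first-order in c(starting material), with a constant proportional to c(free catalyst).

Fold this into one number, D. Early target, as a fraction, is 0.5 D times the square of t over dosing time. Amber's reading at 15.0 min gives D = 3.53, the dosing number: how many first-order lifetimes of starting material fit into the dosing time. Scaled by catalyst, violet gets 1.65, and its own reading at 25.0 min gives 1.62.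

The reacted fraction at time t is then t/t_dose − (1 − exp(−D t/t_dose))/D. Test it: for amber at 60.0 min it gives 48.7%, but the reading is 36.3%. One number is not enough. The share of the reckoned amount read as target at that time is 0.683 for violet, 0.746 for amber and 0.726 for green, readings that lie close together while free catalyst goes from 0.56 mM to 2.7 mM. Assume that the share depends on the clock and falls exponentially, which gives 0.643 at 80 min. With D of 8.82 for north and 1.47 for east, my reckoning gives 57.0% and 30.6%, with the flasks ranked by catalyst at both times.

The forecast gives the same orders, north > south > south-east > east and north > south > south-east > east, but other levels: 60% and 25.5%. Its ground: “This suggests first-order catalyst death”.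

The flasks give north > south > south-east > east at 80 min and north > south > south-east > east at 15 min, with 54.8% on top and 27.1% at the bottom.

    free catalyst → spent catalyst (k = 4.00 × 10⁻⁶ /s)
    target → over-reaction product (k = 2.50 × 10⁻⁴ /s)
    catalyst intermediate B ⇌ released group + catalyst intermediate C (K = 0.200 M, k = 1.10 /s)
    starting material + catalyst intermediate A → catalyst intermediate B (k = 2.10 /M/s)
    reagent + free catalyst ⇌ catalyst intermediate A (K = 0.590 /M, k = 0.260 /M/s)
    catalyst intermediate C ⇌ catalyst intermediate D (K = 72.0, k = 1.60 /s)
    catalyst intermediate D → free catalyst + target (k = 1.10 /s)

North at 80.0 min holds 54.8% target and 36.4% over-reaction product, so 91.2% has reacted against 88.7% from D. The flask has what D lacks: target going on to over-reaction product, with a half-life by that step alone of 46 min in north. The neighbour of north charged with 0.750 mM free catalyst has D = 2.20, which reckons 38.3% target. That flask holds 43.6% starting material, 20.7% over-reaction product and 35.7% target.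

All runs are simulated with constants of no real substance; the scatter is artificial.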